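The numbers in the tables come from a simulation with constants of no real substance; scatter was added.

The vessel is closed, stirred and isothermal, and the north-west run in it slows far too early for a flask with electrophile still present.

| setting | north-west | ochre | violet |
|---|---|---|---|
| electrophile | 0.15 M | 0.10 M | 0.10 M |
| nucleophile | 0.15 M | 0.150 M | 0.220 M |
| remark | run made earlier |  |  |
| time |  | 25 h | 25 h |

north-west run (percent of the electrophile charged)

| time / h | electrophile / % | product / % |
|---|---|---|
| 4.00 | 83.0 | 16.3 |
| 8.00 | 74.2 | 26.5 |
| 12.0 | 69.6 | 31.7 |
| 15.0 | 67.6 | 35.6 |

(scatter of a reading: 1 percentage point)



- part of the electrophile that has reacted at the end, ochre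
- part of the electrophile that has reacted at the end, violet
- what raising the concentration of nucleophile from its lowest to its highest value here does to the part of the electrophile that has reacted (changes below 5 percentage points count as none) (no change / it falls / it rises)

In the north-west flask, the rate per electrophile left falls from 0.0466 h⁻¹ over the first gap to 0.0280 h⁻¹ over the second. Drawn straight against the part reacted, this line reaches zero at 40.9%. I take that point for the end of free nucleophile, so I read a nucleophile cost, the nucleophile charged per electrophile reacted, of 2.45, a reading that carries the scatter. Equivalents over cost give a wall: 61.3% for ochre and 89.9% for violet. Both stand below the whole charge, so on this reading nucleophile is the limiting reagent.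

The same line gives ochre a start rate of 0.0588 h⁻¹. Two pseudo-first-order versions of ochre bracket it. With electrophile held at its whole charge, I reckon 55.7% for ochre by 25 h. With electrophile held at what the wall leaves, I reckon 37.1%. In this picture electrophile runs between those levels, so I put ochre between the two, and integrating gives me 48.9%. The same integration gives violet 65.7%.

The forecast says “this looks like a reversible addition” and gives 38% and 49%, lower than mine; on the trend, it rises, we agree.

The flasks give 47.4% for ochre and 59.9% for violet: it rises, by 13 percentage points.

    nucleophile + acid set free ⇌ protonated nucleophile, settled at all times (K = 16000 M⁻¹)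
    electrophile + nucleophile ⇌ acid set free + product (K = 3.50, k = 0.00730 M⁻¹ min⁻¹)
    2 nucleophile → homo dimer (k = 0.00240 M⁻¹ min⁻¹)

Neither ochre nor violet has come to rest at 25 h. Ochre still holds 15% of its nucleophile free, less than its 53% of electrophile. In ochre, ten times the time adds 11 points and stands at 58.7%, with 0.804% nucleophile free, beside my wall of 61.3%. For a neighbour of ochre charged with 0.17 M electrophile my wall reads 36.1%, and that flask stands at 35.9% after 25.0 h, with 5.1% nucleophile free. Violet gains 15 points in the longer time and reaches 74.8%, with 0.909% nucleophile free.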